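The target is a 1,4-naphthoquinone (ring A quinone, ring B benzo, ring C dimethoxyphenyl) in which C2, the methoxy-bearing carbon, lies between the C1 carbonyl (peri to the C8 aryl group) and C3. Because C2 carries a heteroatom, it is introduced as a chlorocarbene carbon: dichlorocarbene is inserted between the carbonyl carbon and the α-carbon of a 7-aryl-5-methoxy-1-indanone, used as its tert-butyldimethylsilyl enol ether. One operation forms C1–C2 and C2–C3, expands the five-membered ring to aromatic ring A and leaves chlorine at C2 for later exchange by methoxide. The indanone is assembled by Suzuki coupling of a triflate derived from 5,7-dimethoxy-1-indanone.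

Key step: step 6

Assumption: 3-(3,5-dimethoxyphenyl)propanoic acid is taken as the commercial entry point; if 5,7-dimethoxy-1-indanone (2) is bought instead, step 1 is skipped.

Remark on numbering and stereochemistry: in 1H-indene numbering the enol ether 8 carries the siloxy group at C3, the aryl group at C4 and the methoxy group at C6 (C1, C7 and C5 of the parent indanone). The target has no stereocentre; the transient cyclopropane 10 is racemic.

Step 1
Reactants: 1 3-(3,5-dimethoxyphenyl)propanoic acid
Product: 2 5,7-dimethoxy-2,3-dihydro-1H-inden-1-one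
Conditions: MeSO3H (neat), 90 °C
Reagents that add atoms: none
Why: Intramolecular Friedel–Crafts acylation in a strong protic acid should close the five-membered ketone cleanly, because the two ring positions ortho to the side chain are equivalent and each is activated by one ortho and one para methoxy group, so only one indanone is possible.

Step 2
Reactants: 2 5,7-dimethoxy-2,3-dihydro-1H-inden-1-one
Product: 4 7-hydroxy-5-methoxy-2,3-dihydro-1H-inden-1-one, via dichloroboryl ether 3 (not isolated)
Conditions: BCl3 (1.5 equiv), CH2Cl2, −78 °C to 0 °C; then H2O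
Reagents that add atoms: none
Why: Chelation-controlled Lewis acid ether cleavage: BCl3 binds the C1 carbonyl oxygen and the neighbouring C7 methoxy oxygen in a six-membered chelate, so chloride removes only that methyl group, and the remote C5 methyl ether should survive at low temperature.

Step 3
Reactants: 4 7-hydroxy-5-methoxy-2,3-dihydro-1H-inden-1-one
Product: 5 6-methoxy-3-oxo-2,3-dihydro-1H-inden-4-yl trifluoromethanesulfonate
Conditions: Tf2O (1.2 equiv), pyridine, CH2Cl2, 0 °C
Reagents that add atoms: trifluoromethanesulfonic anhydride, O=S(=O)(OS(=O)(=O)C(F)(F)F)C(F)(F)F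
Why: Sulfonylation of the phenol with triflic anhydride and pyridine is a standard aryl triflate synthesis, and the anhydride is reactive enough to overcome the hydrogen bond between the C7 hydroxyl and the carbonyl.

Step 4
Reactants: 5 6-methoxy-3-oxo-2,3-dihydro-1H-inden-4-yl trifluoromethanesulfonate; 6 (3,4-dimethoxyphenyl)boronic acid
Product: 7 7-(3,4-dimethoxyphenyl)-5-methoxy-2,3-dihydro-1H-inden-1-one
Conditions: Pd(PPh3)4 (5 mol %), K3PO4, 1,4-dioxane–H2O, 90 °C
Reagents that add atoms: none
Why: Suzuki–Miyaura coupling: the ortho carbonyl group makes the C–OTf bond electron-poor, which favours oxidative addition to zerovalent palladium, and the mild phosphate base leaves the enolisable ketone and the methyl ethers untouched.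

Step 5
Reactants: 7 7-(3,4-dimethoxyphenyl)-5-methoxy-2,3-dihydro-1H-inden-1-one
Product: 8 tert-butyl{[4-(3,4-dimethoxyphenyl)-6-methoxy-1H-inden-3-yl]oxy}dimethylsilane
Conditions: TBSOTf (1.3 equiv), Et3N, CH2Cl2, 0 °C to rt
Reagents that add atoms: tert-butyldimethylsilyl trifluoromethanesulfonate, CC(C)(C)[Si](C)(C)OS(=O)(=O)C(F)(F)F
Why: Soft enolisation with in situ O-silylation (silyl enol ether formation) can only occur toward C2, the sole α-carbon bearing hydrogen, and the tert-butyldimethylsilyl group is chosen because its enol ether tolerates chromatography and tert-butoxide far better than a trimethylsilyl ether would.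

Step 6
Reactants: 8 tert-butyl{[4-(3,4-dimethoxyphenyl)-6-methoxy-1H-inden-3-yl]oxy}dimethylsilane; 9 chloroform
Product: 12 2-chloro-8-(3,4-dimethoxyphenyl)-6-methoxynaphthalen-1-ol, via dichlorocyclopropane 10 (not isolated), via silyl naphthyl ether 11 (not isolated)
Conditions: CHCl3 (3 equiv), KOtBu (6 equiv, in portions), hexane–toluene, −20 °C to rt; then Bu4NF, THF, rt; aq. NH4Cl
Reagents that add atoms: none
Why: Dichlorocarbene, formed from chloroform by α-elimination, adds in a concerted [2+1] cheletropic fashion to the electron-rich enol ether C=C of 8 to give the cis-fused siloxy dichlorocyclopropane 10, whose strained bicyclo[3.1.0] unit undergoes disrotatory two-electron electrocyclic opening with loss of the endo chloride, pushed by the siloxy oxygen, after which the oxocarbenium ion loses the C4 proton to tert-butoxide to give the aromatic silyl ether 11 that fluoride unmasks. The closest known reaction type is the dihalocarbene ring expansion of indenes and of cyclic ketone silyl enol ethers to 2-halonaphthalenes and 2-halo enones. Ring A is not closed by a cyclisation but arises by one-carbon enlargement of the five-membered ring: the cyclopropane forms by cheletropic addition and the six-membered ring by cleavage of the shared C–C bond in a cyclopropyl-to-allyl cation opening. No stereocentre remains, because the two transient cyclopropane stereocentres of racemic 10 are destroyed on aromatisation. The step needs chemoselectivity for the enol ether over the three methoxyarene rings and a defined site of insertion, and both are secured because the siloxy-substituted C=C is the only non-aromatic, strongly nucleophilic π bond, so the new carbon ends up between the former carbonyl carbon (C1) and the former α-carbon (C3) with the retained chlorine at C2. The silyl group stays on oxygen while carbene is being generated, which shields the naphthol oxygen from Reimer–Tiemann-type attack.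

Step 7
Reactants: 12 2-chloro-8-(3,4-dimethoxyphenyl)-6-methoxynaphthalen-1-ol
Product: 13 2-chloro-8-(3,4-dimethoxyphenyl)-6-methoxynaphthalene-1,4-dione
Conditions: (KSO3)2NO (2.5 equiv), KH2PO4 buffer, acetone–H2O, rt
Reagents that add atoms: potassium nitrosodisulfonate (Fremy's salt), [K+].[K+].[O]N(S(=O)(=O)[O-])S(=O)(=O)[O-]
Why: Teuber oxidation: one nitroxyl radical removes the phenolic hydrogen and a second one bonds through oxygen to C4, the only open position conjugated to the phenoxyl radical since C2 carries chlorine, and loss of imidodisulfonate then gives the 1,4-quinone while the methyl ethers stay inert.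

Step 8
Reactants: 13 2-chloro-8-(3,4-dimethoxyphenyl)-6-methoxynaphthalene-1,4-dione
Product: 14 8-(3,4-dimethoxyphenyl)-2,6-dimethoxynaphthalene-1,4-dione
Conditions: NaOMe (1.1 equiv), MeOH–THF, 0 °C
Reagents that add atoms: sodium methoxide, [Na+].[O-]C
Why: Addition–elimination (vinylogous nucleophilic acyl substitution) on the 2-chloro-1,4-quinone: methoxide adds to C2, which is β to the C4 carbonyl, and chloride is expelled, whereas addition at C3 is reversible, leads to no leaving-group loss and is disfavoured because the C6 methoxy group donates into the C1 carbonyl.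

Compound list
1 | 3-(3,5-dimethoxyphenyl)propanoic acid | COc1cc(CCC(=O)O)cc(OC)c1 | starting material
2 | 5,7-dimethoxy-2,3-dihydro-1H-inden-1-one | O=C1CCc2cc(OC)cc(OC)c21 | intermediate
3 | 7-(dichloroboryloxy)-5-methoxy-2,3-dihydro-1H-inden-1-one, boron chelated by the C1 carbonyl (not isolated) | O=C1CCc2cc(OC)cc(OB(Cl)Cl)c21 | intermediate
4 | 7-hydroxy-5-methoxy-2,3-dihydro-1H-inden-1-one | O=C1CCc2cc(OC)cc(O)c21 | intermediate
5 | 6-methoxy-3-oxo-2,3-dihydro-1H-inden-4-yl trifluoromethanesulfonate | O=C1CCc2cc(OC)cc(OS(=O)(=O)C(F)(F)F)c21 | intermediate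
6 | (3,4-dimethoxyphenyl)boronic acid | COc1ccc(B(O)O)cc1OC | starting material
7 | 7-(3,4-dimethoxyphenyl)-5-methoxy-2,3-dihydro-1H-inden-1-one | O=C1CCc2cc(OC)cc(-c3ccc(OC)c(OC)c3)c21 | intermediate
8 | tert-butyl{[4-(3,4-dimethoxyphenyl)-6-methoxy-1H-inden-3-yl]oxy}dimethylsilane (silyl enol ether of 7) | CC(C)(C)[Si](C)(C)OC1=CCc2cc(OC)cc(-c3ccc(OC)c(OC)c3)c21 | intermediate
9 | chloroform | ClC(Cl)Cl | starting material
10 | 1a-(tert-butyldimethylsilyloxy)-1,1-dichloro-2-(3,4-dimethoxyphenyl)-4-methoxy-1,1a,6,6a-tetrahydrocyclopropa[a]indene, racemic, cis ring fusion, one enantiomer drawn (not isolated) | CC(C)(C)[Si](C)(C)O[C@@]12c3c(-c4ccc(OC)c(OC)c4)cc(OC)cc3C[C@@H]1C2(Cl)Cl | intermediate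
11 | tert-butyl{[2-chloro-8-(3,4-dimethoxyphenyl)-6-methoxynaphthalen-1-yl]oxy}dimethylsilane (not isolated) | CC(C)(C)[Si](C)(C)Oc1c(Cl)ccc2cc(OC)cc(-c3ccc(OC)c(OC)c3)c12 | intermediate
12 | 2-chloro-8-(3,4-dimethoxyphenyl)-6-methoxynaphthalen-1-ol | Oc1c(Cl)ccc2cc(OC)cc(-c3ccc(OC)c(OC)c3)c12 | intermediate
13 | 2-chloro-8-(3,4-dimethoxyphenyl)-6-methoxynaphthalene-1,4-dione | O=C1C(Cl)=CC(=O)c2cc(OC)cc(-c3ccc(OC)c(OC)c3)c21 | intermediate
14 | 8-(3,4-dimethoxyphenyl)-2,6-dimethoxynaphthalene-1,4-dione | COC1=CC(=O)c2cc(OC)cc(-c3ccc(OC)c(OC)c3)c2C1=O | target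

Total step count: 8
Longest linear sequence: 8 steps (1 to 14); the boronic acid 6 and chloroform 9 enter as purchased reagents.

Steps most likely to fail

Step 6 (carbene ring expansion). Three things may go wrong. tert-Butoxide may strip the silyl group before the carbene is captured, which returns the ketone. Carbene addition may be slowed by crowding at C1 between the silyl ether and the peri aryl group. Excess carbene may attack the electron-rich naphthol once it is desilylated. The fallback sets out from 8 and runs the one-carbon insertion with a methylene unit in stages. Simmons–Smith cyclopropanation (Et2Zn, CH2I2, CH2Cl2, 0 °C) should give the siloxycyclopropane F1. FeCl3 in DMF at 0 °C opens it oxidatively through the cyclopropyloxy radical, with cleavage of the shared bond and chlorine transfer, to the racemic 3-chlorotetralone F2. NaOAc in methanol eliminates HCl with aromatisation to the parent naphthol F3. Ortho-selective chlorination (SO2Cl2, catalytic 2,2,6,6-tetramethylpiperidine, toluene) then comes back to the route at 12.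

Step 8 (chloride to methoxide exchange). Methoxide may add at C3 in place of C2, add a second time to the methoxyquinone, or cause base-induced degradation of the quinone. The fallback sets out from 8 and places the methoxy group on the arene before any quinone exists. CHBr3 and KOtBu (hexane–toluene, −20 °C to rt), followed by Bu4NF, should lead through the dibromocyclopropane F4 and the bromo silyl ether F5 to the bromonaphthol F6. Copper-catalysed Ullmann-type methanolysis of the ortho-bromophenol (NaOMe, CuBr, MeOH–DMF, 110 °C) gives the methoxynaphthol F7. Oxidation of F7 with (KSO3)2NO at the free C4 position comes back to the route at 14.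

Step 7 (phenol to quinone oxidation). The water-soluble radical may react slowly with the lipophilic phenol, whose hydroxyl is flanked by chlorine and the peri aryl group, and phenoxyl radical coupling may compete with oxygen transfer. The fallback sets out from 12 and replaces the radical oxidation by a two-electron oxidative dearomatisation. PhI(OAc)2 (2.2 equiv) in methanol at 0 °C should give the quinone monoketal F8 by two successive methanol additions at C4. Dilute aqueous HCl in THF hydrolyses the ketal and comes back to the route at 13.

Further compounds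
F1 | step 6 | 1a-(tert-butyldimethylsilyloxy)-2-(3,4-dimethoxyphenyl)-4-methoxy-1,1a,6,6a-tetrahydrocyclopropa[a]indene, racemic, one enantiomer drawn | CC(C)(C)[Si](C)(C)O[C@@]12c3c(-c4ccc(OC)c(OC)c4)cc(OC)cc3C[C@@H]1C2
F2 | step 6 | 3-chloro-8-(3,4-dimethoxyphenyl)-6-methoxy-3,4-dihydronaphthalen-1(2H)-one, racemic | O=C1CC(Cl)Cc2cc(OC)cc(-c3ccc(OC)c(OC)c3)c21
F3 | step 6 | 8-(3,4-dimethoxyphenyl)-6-methoxynaphthalen-1-ol | Oc1cccc2cc(OC)cc(-c3ccc(OC)c(OC)c3)c12
F4 | step 8 | 1a-(tert-butyldimethylsilyloxy)-1,1-dibromo-2-(3,4-dimethoxyphenyl)-4-methoxy-1,1a,6,6a-tetrahydrocyclopropa[a]indene, racemic, one enantiomer drawn | CC(C)(C)[Si](C)(C)O[C@@]12c3c(-c4ccc(OC)c(OC)c4)cc(OC)cc3C[C@@H]1C2(Br)Br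
F5 | step 8 | tert-butyl{[2-bromo-8-(3,4-dimethoxyphenyl)-6-methoxynaphthalen-1-yl]oxy}dimethylsilane | CC(C)(C)[Si](C)(C)Oc1c(Br)ccc2cc(OC)cc(-c3ccc(OC)c(OC)c3)c12
F6 | step 8 | 2-bromo-8-(3,4-dimethoxyphenyl)-6-methoxynaphthalen-1-ol | Oc1c(Br)ccc2cc(OC)cc(-c3ccc(OC)c(OC)c3)c12
F7 | step 8 | 8-(3,4-dimethoxyphenyl)-2,6-dimethoxynaphthalen-1-ol | COc1ccc2cc(OC)cc(-c3ccc(OC)c(OC)c3)c2c1O
F8 | step 7 | 2-chloro-8-(3,4-dimethoxyphenyl)-4,4,6-trimethoxynaphthalen-1(4H)-one | O=C1C(Cl)=CC(OC)(OC)c2cc(OC)cc(-c3ccc(OC)c(OC)c3)c21
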